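**Retrosynthetic overview**
- Ring D is cut by a Diels–Alder disconnection at C8 and C9, which gives myrcene and a 12-hydroxy-11,14-quinone carrying the 6α-formyl group (rings A, B, C).
- The quinone comes from a resorcinol, and the resorcinol from a 2-isopropyl-1,3-dione closed by a Dieckmann reaction (C13–C14). The formyl carbon C7 is added at benzylic C6 by way of the C6 ketone.
- The route rests on the trans-fused hydrindane of rings A and B: quaternary C10 with its β-methyl, C5 with its α-hydrogen, gem-dimethyl C4. This is sclareolide with ring B contracted. A Wolff contraction of the 7-diazo-8-ketone makes the labdane C7–C9 bond (target C8–C9), and labdane C7, C8, C11, C12 become target C8, C14, C11, C12.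
- Order of rings: A (from sclareolide), B (step 6), C (step 10, aromatised in step 11), D (step 16).

Key step: step 6

Remark: labdane numbering is used up to compound 16 and target (abietane-type) numbering from compound 17 on (formyl carbon C7 on C6; ring C = C8, C9, C11–C14); compounds that are epimer, tautomer or alkene-isomer mixtures at centres that later become sp2 or are equilibrated are drawn as the expected main form.

**Step 1**
Reactants: 1 (+)-sclareolide
Product: 2 13,14,15,16-tetranorlabdane-8α,12-diol
Conditions: LiAlH4, THF, 0 °C to reflux; aq NaOH work-up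
Reagents that add atoms: none
Why: Hydride reduction of the lactone opens it to the primary C12 alcohol and the tertiary 8α-alcohol and leaves C5, C9 and C10 untouched.

**Step 2**
Reactants: 2 13,14,15,16-tetranorlabdane-8α,12-diol
Product: 3 12-(tert-butyldimethylsilyloxy)-13,14,15,16-tetranorlabdan-8α-ol
Conditions: TBSCl, imidazole, DMF, 0 °C to rt
Reagents that add atoms: tert-butyldimethylsilyl chloride, CC(C)(C)[Si](C)(C)Cl
Why: Silylation under these conditions should take only the primary hydroxyl, since the tertiary 8α-hydroxyl is too hindered to react.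

**Step 3**
Reactants: 3 12-(tert-butyldimethylsilyloxy)-13,14,15,16-tetranorlabdan-8α-ol
Product: 5 12-(tert-butyldimethylsilyloxy)-13,14,15,16-tetranorlabd-8(17)-ene, via 8α-chlorosulfite 4 (not isolated)
Conditions: SOCl2, pyridine, CH2Cl2, −78 °C
Reagents that add atoms: none
Why: Dehydration of the tertiary alcohol through its equatorial chlorosulfite, which has no antiperiplanar ring hydrogen, so elimination should take a hydrogen of the axial C17 methyl and give mainly the exocyclic alkene; ring-alkene isomers are removed after step 4.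

**Step 4**
Reactants: 5 12-(tert-butyldimethylsilyloxy)-13,14,15,16-tetranorlabd-8(17)-ene
Product: 7 12-(tert-butyldimethylsilyloxy)-13,14,15,16,17-pentanorlabdan-8-one, via spiro-ozonide 6 (not isolated)
Conditions: O3, CH2Cl2, −78 °C; then Me2S, −78 °C to rt
Reagents that add atoms: ozone, [O-][O+]=O
Why: Ozonolysis with reductive work-up cuts off C17 and gives the 8-ketone; C9 already holds its side chain equatorial and should not epimerise.

**Step 5**
Reactants: 7 12-(tert-butyldimethylsilyloxy)-13,14,15,16,17-pentanorlabdan-8-one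
Product: 9 7-diazo-12-(tert-butyldimethylsilyloxy)-13,14,15,16,17-pentanorlabdan-8-one, via 7-trifluoroacetyl ketone 8 (not isolated)
Conditions: LiN(SiMe3)2, THF, −78 °C; CF3CO2CH2CF3; 5% aq HCl work-up; then 4-acetamidobenzenesulfonyl azide, Et3N, H2O, MeCN, rt
Reagents that add atoms: 4-acetamidobenzenesulfonyl azide, CC(=O)Nc1ccc(cc1)S(=O)(=O)N=[N+]=[N-]
Why: Detrifluoroacetylative diazo transfer, in which the kinetic enolate forms at the C7 methylene (the C9 methine is hindered), is trifluoroacetylated, and the activated position then takes the diazo group with loss of the trifluoroacetyl group.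

**Step 6**
Reactants: 9 7-diazo-12-(tert-butyldimethylsilyloxy)-13,14,15,16,17-pentanorlabdan-8-one
Product: 11 methyl 12-(tert-butyldimethylsilyloxy)-9(8→7)abeo-13,14,15,16,17-pentanorlabdan-8-oate (7β-ester), via ring-contracted ketene 10 (not isolated)
Conditions: hν (medium-pressure Hg lamp, Pyrex filter), MeOH, 0 °C
Reagents that add atoms: methanol, CO
Why: Irradiation of the ring diazo ketone, which is locked s-cis, expels N2 while C9 shifts from the carbonyl carbon C8 to C7 to give ketene 10, which methanol adds to; the closest known reaction type is the photochemical Wolff ring contraction of 2-diazocyclohexanones. Ring B is closed as a cyclopentane (C5, C6, C7, C9, C10) by ring contraction and not by cyclisation: the C7–C9 bond forms as the C8–C9 bond breaks, and C8 leaves the ring as the ester carbon. C9 migrates with retention, so C5, C9 and C10 keep the configuration of sclareolide and the hydrindane stays trans-fused. The one new stereocentre, C7, is set by protonation of the ester enol from the α face, away from the axial C10 methyl and the C9 side chain, which should give mainly the 7β-ester; this centre is epimerisable and becomes sp2 in ring C, so its ratio does not matter. The step needs the 1,2-carbon shift to win over a 1,2-hydride shift from C6 and over O–H insertion; the fixed s-cis geometry under direct photolysis and the fact that C9 is the only group on C8 that can migrate should secure this.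

**Step 7**
Reactants: 11 methyl 12-(tert-butyldimethylsilyloxy)-9(8→7)abeo-13,14,15,16,17-pentanorlabdan-8-oate
Product: 12 8-methyl hydrogen 9(8→7)abeo-13,14,15,16,17-pentanorlabdane-8,12-dioate (C12 acid)
Conditions: CrO3, H2SO4, H2O, acetone, 0 °C
Reagents that add atoms: water, O
Why: Jones oxidation, in which the aqueous acid cleaves the primary silyl ether and hexavalent chromium takes the alcohol through the aldehyde hydrate to the acid in one operation, so no hydroxy ester builds up that could lactonise onto the cis ester.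

**Step 8**
Reactants: 13 1-bromo-2-methylpropane
Product: 14 isobutylmagnesium bromide
Conditions: Mg, I2 (cat.), THF, reflux
Reagents that add atoms: magnesium, [Mg]
Why: Grignard formation from a primary alkyl bromide.

**Step 9**
Reactants: 12 8-methyl hydrogen 9(8→7)abeo-13,14,15,16,17-pentanorlabdane-8,12-dioate; 14 isobutylmagnesium bromide
Product: 16 methyl ester carrying the 9β-(4-methyl-2-oxopentyl) side chain, via acid chloride 15 (not isolated)
Conditions: (COCl)2, DMF (cat.), CH2Cl2, 0 °C to rt, evaporate; then 14, Fe(acac)3 (iron tris(pentane-2,4-dionate), 3 mol %), THF, −78 °C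
Reagents that add atoms: none
Why: Iron-catalysed acylation of the Grignard reagent by the acid chloride should stop at the ketone and be much faster at −78 °C than addition to the methyl ester.

**Step 10**
Reactants: 16 methyl ester carrying the 9β-(4-methyl-2-oxopentyl) side chain
Product: 17 tricyclic 12-hydroxy-13-isopropyl-12-en-14-one (enol form of the ring C 1,3-dione)
Conditions: KOt-Bu, THF, 0 °C to rt; aq HCl
Reagents that add atoms: none
Why: Dieckmann-type Claisen condensation in which the C13 enolate of the ketone attacks the ester carbon C14 in a 6-exo-trig closure of ring C, driven by the stabilised enolate of the 2-alkyl-1,3-dione; both C8 epimers converge.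

**Step 11**
Reactants: 17 tricyclic 12-hydroxy-13-isopropyl-12-en-14-one
Product: 19 12,14-bis(tert-butyldimethylsilyloxy)-13-isopropyl arene with aromatic ring C, via bis-silyl dienol ether 18 (not isolated)
Conditions: TBSOTf, Et3N, CH2Cl2, 0 °C to rt; aq NaHCO3 work-up; then DDQ, PhMe, 0 °C
Reagents that add atoms: tert-butyldimethylsilyl triflate, CC(C)(C)[Si](C)(C)OS(=O)(=O)C(F)(F)F
Why: Dehydrogenative aromatisation, in which double O-silylation gives a cyclohexa-1,3-diene with two silyloxy groups, DDQ abstracts hydride to an arenium ion and proton loss gives the resorcinol bis-silyl ether; C8 and C9 become sp2 and C5 and C10 are not touched.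

**Step 12**
Reactants: 19 12,14-bis(tert-butyldimethylsilyloxy)-13-isopropyl arene
Product: 20 6-ketone of 19
Conditions: CrO3 (10 mol %), t-BuOOH (70% in water), CH2Cl2, rt
Reagents that add atoms: tert-butyl hydroperoxide, CC(C)(C)OO
Why: Benzylic C–H oxidation at C6, the only benzylic methylene, since C10 is quaternary and the isopropyl C–H lies in the plane of the arene between two silyloxy groups.

**Step 13**
Reactants: 20 6-ketone of 19
Product: 21 6-(methoxymethylene) compound (E/Z mixture)
Conditions: Ph3P(CH2OMe)Cl, KN(SiMe3)2, THF, 0 °C; then 20, 0 °C to 50 °C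
Reagents that add atoms: (methoxymethyl)triphenylphosphonium chloride, COC[P+](c1ccccc1)(c1ccccc1)c1ccccc1.[Cl-]
Why: Wittig methoxymethylenation brings in the formyl carbon C7, with the small ylide expected to add from the α face; enolisation toward C5 should be slow because the C5 hydrogen sits between two quaternary carbons.

**Step 14**
Reactants: 21 6-(methoxymethylene) compound
Product: 23 12,14-dihydroxy-13-isopropyl arene with 6α-formyl group, via resorcinol enol ether 22 (not isolated)
Conditions: Bu4NF, THF, 0 °C; then 2 M aq HCl, THF, 40 °C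
Reagents that add atoms: water, O
Why: Fluoride cleaves the aryl silyl ethers, and aqueous acid hydrolyses the enol ether and equilibrates C6 through the enol to the α-formyl epimer, which is trans to the C5–C4 bond and clear of the axial C10 methyl (thermodynamic control).

**Step 15**
Reactants: 23 12,14-dihydroxy-13-isopropyl arene with 6α-formyl group
Product: 24 6α-formyl-12-hydroxy-13-isopropyl-11,14-quinone (rings A, B, C)
Conditions: (KSO3)2NO, KH2PO4, H2O/acetone, 0 °C to rt
Reagents that add atoms: potassium nitrosodisulfonate, [K+].[K+].[O]N(S(=O)(=O)[O-])S(=O)(=O)[O-]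
Why: Teuber oxidation of the C14 phenol at its free para position C11 gives the 11,14-quinone with the 12-hydroxyl kept as the enol; oxidation ortho to the C12 phenol would give a tautomer of the same compound.

**Step 16**
Reactants: 24 6α-formyl-12-hydroxy-13-isopropyl-11,14-quinone; 25 myrcene
Product: 26 target compound CNP0239256.1
Conditions: 25 (excess), Er(fod)3 (erbium tris(6,6,7,7,8,8,8-heptafluoro-2,2-dimethyloctane-3,5-dionate), 10 mol %), CH2Cl2, rt, dark
Reagents that add atoms: none
Why: Lewis acid-promoted Diels–Alder reaction at the C8=C9 bond, in which the lanthanide on the C14 carbonyl (the more basic, vinylogous-acid carbonyl, also within reach of the formyl oxygen) should make C9 the electrophilic end that takes the more nucleophilic CH2 on the substituted diene carbon, while the diene adds to the α face opposite the axial C10 methyl and so sets C8 and C9 with a cis fusion of rings C and D.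

**Compound list**
1 | (+)-sclareolide | C[C@]12CCCC([C@@H]1CC[C@@]3([C@@H]2CC(=O)O3)C)(C)C | starting material
2 | 13,14,15,16-tetranorlabdane-8α,12-diol | C[C@@]1(O)CC[C@H]2C(C)(C)CCC[C@]2(C)[C@H]1CCO | intermediate
3 | 12-(tert-butyldimethylsilyloxy)-13,14,15,16-tetranorlabdan-8α-ol | C[C@@]1(O)CC[C@H]2C(C)(C)CCC[C@]2(C)[C@H]1CCO[Si](C)(C)C(C)(C)C | intermediate
4 | 8α-chlorosulfite of 3 | C[C@@]1(OS(Cl)=O)CC[C@H]2C(C)(C)CCC[C@]2(C)[C@H]1CCO[Si](C)(C)C(C)(C)C | intermediate
5 | 12-(tert-butyldimethylsilyloxy)-13,14,15,16-tetranorlabd-8(17)-ene | C=C1CC[C@H]2C(C)(C)CCC[C@]2(C)[C@H]1CCO[Si](C)(C)C(C)(C)C | intermediate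
6 | spiro-ozonide of 5 (1,2,4-trioxolane at C8) | C1OC2(OO1)CC[C@H]3C(C)(C)CCC[C@]3(C)[C@H]2CCO[Si](C)(C)C(C)(C)C | intermediate
7 | 12-(tert-butyldimethylsilyloxy)-13,14,15,16,17-pentanorlabdan-8-one | O=C1CC[C@H]2C(C)(C)CCC[C@]2(C)[C@H]1CCO[Si](C)(C)C(C)(C)C | intermediate
8 | 7-trifluoroacetyl derivative of 7 (C7 epimers and enol) | O=C1C(C(=O)C(F)(F)F)C[C@H]2C(C)(C)CCC[C@]2(C)[C@H]1CCO[Si](C)(C)C(C)(C)C | intermediate
9 | 7-diazo-12-(tert-butyldimethylsilyloxy)-13,14,15,16,17-pentanorlabdan-8-one | O=C1C(=[N+]=[N-])C[C@H]2C(C)(C)CCC[C@]2(C)[C@H]1CCO[Si](C)(C)C(C)(C)C | intermediate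
10 | ring-contracted ketene (C8 exocyclic on C7) | O=C=C1C[C@H]2C(C)(C)CCC[C@]2(C)[C@H]1CCO[Si](C)(C)C(C)(C)C | intermediate
11 | methyl 12-(tert-butyldimethylsilyloxy)-9(8→7)abeo-13,14,15,16,17-pentanorlabdan-8-oate (trans-hydrindane, 7β-CO2Me, 9β-CH2CH2OTBS, 5α-H, 10β-CH3) | COC(=O)[C@H]1C[C@H]2C(C)(C)CCC[C@]2(C)[C@H]1CCO[Si](C)(C)C(C)(C)C | intermediate
12 | 8-methyl hydrogen 9(8→7)abeo-13,14,15,16,17-pentanorlabdane-8,12-dioate | COC(=O)[C@H]1C[C@H]2C(C)(C)CCC[C@]2(C)[C@H]1CC(O)=O | intermediate
13 | 1-bromo-2-methylpropane | CC(C)CBr | starting material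
14 | isobutylmagnesium bromide | CC(C)C[Mg]Br | intermediate
15 | acid chloride of 12 | COC(=O)[C@H]1C[C@H]2C(C)(C)CCC[C@]2(C)[C@H]1CC(=O)Cl | intermediate
16 | methyl ester carrying the 9β-(4-methyl-2-oxopentyl) side chain | COC(=O)[C@H]1C[C@H]2C(C)(C)CCC[C@]2(C)[C@H]1CC(=O)CC(C)C | intermediate
17 | tricyclic 12-hydroxy-13-isopropyl-12-en-14-one (ring C dione enol; 8α-H, 9α-H drawn) | O=C1C(C(C)C)=C(O)C[C@H]2[C@@H]1C[C@H]1C(C)(C)CCC[C@@]12C | intermediate
18 | 12,14-bis(tert-butyldimethylsilyloxy) ring C diene | CC(C)C1=C(O[Si](C)(C)C(C)(C)C)C[C@H]2C(=C1O[Si](C)(C)C(C)(C)C)C[C@H]1C(C)(C)CCC[C@@]12C | intermediate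
19 | 12,14-bis(tert-butyldimethylsilyloxy)-13-isopropyl arene (ring C aromatic, 5α-H, 10β-CH3) | CC(C)c1c(O[Si](C)(C)C(C)(C)C)cc2c(c1O[Si](C)(C)C(C)(C)C)C[C@H]1C(C)(C)CCC[C@@]12C | intermediate
20 | 6-ketone of 19 | CC(C)c1c(O[Si](C)(C)C(C)(C)C)cc2c(c1O[Si](C)(C)C(C)(C)C)C(=O)[C@H]1C(C)(C)CCC[C@@]12C | intermediate
21 | 6-(methoxymethylene) compound (E/Z mixture) | CC(C)c1c(O[Si](C)(C)C(C)(C)C)cc2c(c1O[Si](C)(C)C(C)(C)C)C(=COC)[C@H]1C(C)(C)CCC[C@@]12C | intermediate
22 | 12,14-dihydroxy-6-(methoxymethylene) compound | CC(C)c1c(O)cc2c(c1O)C(=COC)[C@H]1C(C)(C)CCC[C@@]12C | intermediate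
23 | 12,14-dihydroxy-13-isopropyl arene with 6α-formyl group | CC(C)c1c(O)cc2c(c1O)[C@H](C=O)[C@H]1C(C)(C)CCC[C@@]12C | intermediate
24 | 6α-formyl-12-hydroxy-13-isopropyl-11,14-quinone | CC(C)C1=C(O)C(=O)C2=C(C1=O)[C@H](C=O)[C@H]1C(C)(C)CCC[C@@]12C | intermediate
25 | myrcene | CC(C)=CCCC(=C)C=C | starting material
26 | CNP0239256.1 | CC(C)=CCCC1=CC[C@@]23C(=O)C(C(C)C)=C(O)C(=O)[C@]2(C1)[C@@]1(C)CCCC(C)(C)[C@@H]1[C@H]3C=O | target

**Step count**
Total: 16 steps. Longest linear sequence: 15 steps (steps 1–7 and 9–16 from sclareolide); step 8 is a one-step side branch.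

**Steps most likely to fail**

1. Step 16. The cycloaddition at the tetrasubstituted C8=C9 bond may be slow, the diene may add in the opposite orientation if the metal sits on the O11/O12 pair and not on O14, or the Lewis acid may set off an ene reaction of the formyl group with the new ring D alkene. The fallback sets out from 24 and comes back at 26. The 12-hydroxyl is capped with Me3SiCHN2 in MeOH/PhMe to give the 12-methoxy quinone aldehyde F1. With the hydroxyl gone, a monodentate Lewis acid (BF3·OEt2, CH2Cl2, −78 °C) binds the vinylogous ester carbonyl C14, which is the known way to fix the orientation in cycloadditions of methoxy-p-quinones, and reaction with 25 should give the 12-O-methyl adduct F2. Hydrolysis of the vinylogous ester with 1 M aq HCl in THF then gives 26.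

2. Step 12. Oxidation of the electron-rich ring C at C11 or loss of the aryl silyl ethers may outrun the benzylic C–H oxidation. The fallback sets out from 17 and comes back at 22. The dione is aromatised with I2 in refluxing MeOH, which should give the 12,14-dimethoxy arene F3 directly. Methyl ethers allow the classical benzylic oxidation with CrO3 in aqueous AcOH to the 12,14-dimethoxy 6-ketone F4. The Wittig reaction of step 13 gives the 12,14-dimethoxy 6-(methoxymethylene) compound F5. NaSEt in DMF at 140 °C cleaves both aryl methyl ethers by attack at methyl without touching the enol ether and gives 22, which is hydrolysed with aqueous HCl as in step 14.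

3. Step 13. The ylide may add too slowly to the hindered, electron-rich aryl ketone and act as a base, so that enolisation toward C5 erodes the trans ring fusion. The fallback sets out from 20 and comes back at 23. Non-basic methylenation with Cp2TiMe2 in PhMe at 65 °C gives the 6-methylene compound F6. Hydroboration–oxidation (9-BBN, THF; then NaBO3) puts the hydroxyl on the new carbon and gives the 6-hydroxymethyl compound F7. Dess–Martin periodinane gives the bis-silyl 6-formyl compound F8. Bu4NF followed by dilute aqueous HCl removes the silyl groups and equilibrates C6 to give 23.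

**Further compounds**
F1 | step 16 | 6α-formyl-12-methoxy-13-isopropyl-11,14-quinone | CC(C)C1=C(OC)C(=O)C2=C(C1=O)[C@H](C=O)[C@H]1C(C)(C)CCC[C@@]12C
F2 | step 16 | 12-O-methyl ether of 26 | CC(C)=CCCC1=CC[C@@]23C(=O)C(C(C)C)=C(OC)C(=O)[C@]2(C1)[C@@]1(C)CCCC(C)(C)[C@@H]1[C@H]3C=O
F3 | step 12 | 12,14-dimethoxy-13-isopropyl arene | CC(C)c1c(OC)cc2c(c1OC)C[C@H]1C(C)(C)CCC[C@@]12C
F4 | step 12 | 12,14-dimethoxy 6-ketone | CC(C)c1c(OC)cc2c(c1OC)C(=O)[C@H]1C(C)(C)CCC[C@@]12C
F5 | step 12 | 12,14-dimethoxy 6-(methoxymethylene) compound | CC(C)c1c(OC)cc2c(c1OC)C(=COC)[C@H]1C(C)(C)CCC[C@@]12C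
F6 | step 13 | 12,14-bis(tert-butyldimethylsilyloxy) 6-methylene compound | CC(C)c1c(O[Si](C)(C)C(C)(C)C)cc2c(c1O[Si](C)(C)C(C)(C)C)C(=C)[C@H]1C(C)(C)CCC[C@@]12C
F7 | step 13 | 12,14-bis(tert-butyldimethylsilyloxy) 6-hydroxymethyl compound (6β drawn, either epimer serves) | CC(C)c1c(O[Si](C)(C)C(C)(C)C)cc2c(c1O[Si](C)(C)C(C)(C)C)[C@@H](CO)[C@H]1C(C)(C)CCC[C@@]12C
F8 | step 13 | 12,14-bis(tert-butyldimethylsilyloxy) 6-formyl compound (6α drawn, epimers converge) | CC(C)c1c(O[Si](C)(C)C(C)(C)C)cc2c(c1O[Si](C)(C)C(C)(C)C)[C@H](C=O)[C@H]1C(C)(C)CCC[C@@]12C
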